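**Retrosynthetic overview**
- Both amide bonds are cut last: the target comes from a (2R,3R)-dihydrobenzofuran diacid and two molecules of agmatine.
- The C5 acrylic acid is cut by a Heck disconnection to a 5-iodide; the C3 carboxylic acid comes from oxidative cleavage of a C3 (E)-propenyl group.
- The dihydrofuran ring is the only ring built (both benzene rings are bought). It is closed at O1–C2 by acid ionisation of a benzylic carbinol, trans to the C3 substituent.
- The C2–C3 bond and the C3 stereocentre come from a [2,3]-Wittig rearrangement of a (S,Z)-allyl benzyl ether, with 1,3-chirality transfer from the stereocentre of (S)-but-3-yn-2-ol.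
- That ether is assembled from 4-(silyloxy)benzaldehyde, (S)-but-3-yn-2-ol and a protected 2-iodophenol by reductive etherification, Sonogashira coupling and semi-hydrogenation.

Assumption: the target is written as the neutral bis-guanidine of the given SMILES; in practice it is isolated from reversed-phase chromatography as its bis-guanidinium salt.

**Route**

Step 1
Reactants: 1 4-(tert-butyldimethylsilyloxy)benzaldehyde; 2 (S)-but-3-yn-2-ol
Product: 3 (S)-tert-butyl[4-(but-3-yn-2-yloxymethyl)phenoxy]dimethylsilane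
Conditions: 2 (1.2 equiv), Et3SiH (1.5 equiv), TMSOTf (10 mol %), CH2Cl2, −78 → −20 °C
Reagents that add atoms: none
Why: Acid-catalysed reductive etherification, in which the hemiacetal of 1 and 2 ionises to an aryl-stabilised oxocarbenium ion that Et3SiH reduces to the benzylic ether, while the propargylic stereocentre of 2 is never ionised and is carried over unchanged.

Step 2
Reactants: 3 (S)-tert-butyl[4-(but-3-yn-2-yloxymethyl)phenoxy]dimethylsilane; 4 1-iodo-2-(methoxymethoxy)benzene
Product: 5 (S)-tert-butyl[4-({4-[2-(methoxymethoxy)phenyl]but-3-yn-2-yl}oxymethyl)phenoxy]dimethylsilane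
Conditions: Pd(PPh3)2Cl2 (2 mol %), CuI (4 mol %), Et3N/THF 1:1, rt
Reagents that add atoms: none
Why: Sonogashira coupling of the terminal alkyne with the aryl iodide under mild amine-base conditions that leave the silyl ether, the acetal and the stereocentre untouched.

Step 3
Reactants: 5 (S)-tert-butyl[4-({4-[2-(methoxymethoxy)phenyl]but-3-yn-2-yl}oxymethyl)phenoxy]dimethylsilane
Product: 6 tert-butyl[4-({(2S,3Z)-4-[2-(methoxymethoxy)phenyl]but-3-en-2-yl}oxymethyl)phenoxy]dimethylsilane
Conditions: H2 (1 atm), 5 % Pd/CaCO3 poisoned with Pb(OAc)2 (Lindlar catalyst), quinoline, EtOAc, rt, stopped after 1 equiv H2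
Reagents that add atoms: none
Why: Lindlar semi-hydrogenation adds H2 syn across the alkyne to give the (Z)-alkene needed for clean chirality transfer, without hydrogenolysis of the benzylic ether.

Step 4
Reactants: 6 tert-butyl[4-({(2S,3Z)-4-[2-(methoxymethoxy)phenyl]but-3-en-2-yl}oxymethyl)phenoxy]dimethylsilane
Product: 7 (1R,2R,3E)-1-[4-(tert-butyldimethylsilyloxy)phenyl]-2-[2-(methoxymethoxy)phenyl]pent-3-en-1-ol
Conditions: n-BuLi (1.5 equiv), THF, −78 → −40 °C; aq. NH4Cl
Reagents that add atoms: none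
Why: [2,3]-Wittig sigmatropic rearrangement, in which the benzylic α-oxy carbanion attacks the alkene terminus suprafacially through a five-membered envelope transition state with the allylic hydrogen turned inside and the methyl group outside (allylic 1,3-strain of the (Z)-alkene), so the bought (S)-centre is transferred to the new (R)-centre bearing the aryl group (C3 of the target) with an (E)-propenyl group, and the (Z)-geometry gives mainly the syn carbinol (any minor carbinol epimer is carried on because step 5 erases it).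

Step 5
Reactants: 7 (1R,2R,3E)-1-[4-(tert-butyldimethylsilyloxy)phenyl]-2-[2-(methoxymethoxy)phenyl]pent-3-en-1-ol
Product: 8 tert-butyldimethyl{4-[(2R,3R)-3-[(E)-prop-1-enyl]-2,3-dihydro-1-benzofuran-2-yl]phenoxy}silane
Conditions: TFA (5 equiv), H2O (5 equiv), CH2Cl2, −20 → 0 °C, short reaction time; aq. NaHCO3
Reagents that add atoms: none
Why: Acid ionises the 4-silyloxybenzylic alcohol to a stabilised benzylic cation that is captured 5-exo by the neighbouring aryl ether oxygen with loss of the methoxymethyl group (cyclodehydration), and the ring closes trans to the C3 propenyl group, so the C3 centre from step 4 sets C2 as (R) whichever carbinol epimer enters.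

Step 6
Reactants: 8 tert-butyldimethyl{4-[(2R,3R)-3-[(E)-prop-1-enyl]-2,3-dihydro-1-benzofuran-2-yl]phenoxy}silane
Product: 10 (2R,3R)-2-[4-(tert-butyldimethylsilyloxy)phenyl]-2,3-dihydro-1-benzofuran-3-carboxylic acid, via aldehyde 9 (not isolated)
Conditions: O3 (1.0 equiv), CH2Cl2/MeOH 4:1, −78 °C, then Me2S, −78 °C → rt, concentrate; then NaClO2, NaH2PO4, 2-methylbut-2-ene, t-BuOH/H2O, 0 °C → rt
Reagents that add atoms: ozone, [O-][O+]=O; sodium chlorite NaClO2, [Na+].[O-]Cl=O
Why: Ozonolysis of the only alkene followed by Pinnick oxidation of the crude aldehyde under buffered, weakly acidic conditions cleaves the propenyl group to the C3 carboxylic acid without enolising the α-aryl aldehyde, so both stereocentres are kept.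

Step 7
Reactants: 10 (2R,3R)-2-[4-(tert-butyldimethylsilyloxy)phenyl]-2,3-dihydro-1-benzofuran-3-carboxylic acid
Product: 11 (2R,3R)-2-[4-(tert-butyldimethylsilyloxy)phenyl]-5-iodo-2,3-dihydro-1-benzofuran-3-carboxylic acid
Conditions: N-iodosuccinimide (1.05 equiv), TFA (0.2 equiv), MeCN, 0 °C → rt
Reagents that add atoms: N-iodosuccinimide, O=C1CCC(=O)N1I
Why: Electrophilic aromatic iodination goes para to the ring oxygen of the dihydrobenzofuran (C5), the most activated free position, while the other ring is para-blocked and carries the weaker, hindered silyloxy donor.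

Step 8
Reactants: 11 (2R,3R)-2-[4-(tert-butyldimethylsilyloxy)phenyl]-5-iodo-2,3-dihydro-1-benzofuran-3-carboxylic acid; 12 acrylic acid
Product: 14 (2R,3R)-5-[(E)-2-carboxyethenyl]-2-(4-hydroxyphenyl)-2,3-dihydro-1-benzofuran-3-carboxylic acid, via silyl diacid 13 (not isolated)
Conditions: 12 (1.5 equiv), Pd(OAc)2 (5 mol %), P(o-tol)3 (10 mol %), Et3N (4 equiv), DMF, 80 °C; then KHF2 (2 equiv), MeOH, rt; 1 M HCl work-up
Reagents that add atoms: none
Why: Mizoroki–Heck coupling of the aryl iodide with acrylic acid gives the (E)-cinnamic acid by syn insertion and syn β-hydride elimination, and bifluoride then cleaves the phenolic silyl ether in the same flask, while the carboxylates are not enolised so C2 and C3 are unaffected.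

Step 9
Reactants: 14 (2R,3R)-5-[(E)-2-carboxyethenyl]-2-(4-hydroxyphenyl)-2,3-dihydro-1-benzofuran-3-carboxylic acid; 15 agmatine sulfate (two molecules are incorporated, one at each carboxyl group)
Product: 17 (2R,3R)-N-(4-guanidinobutyl)-5-{(E)-3-[(4-guanidinobutyl)amino]-3-oxoprop-1-enyl}-2-(4-hydroxyphenyl)-2,3-dihydro-1-benzofuran-3-carboxamide, via bis-NHS ester 16 (not isolated)
Conditions: N-hydroxysuccinimide (2.3 equiv), DCC (2.3 equiv), THF/DMF, 0 °C → rt, filter; then 15 (2.5 equiv in total), NaHCO3, H2O/THF, rt; reversed-phase HPLC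
Reagents that add atoms: agmatine sulfate (the second molecule of 15, which forms the second amide), NC(N)=NCCCCN.OS(=O)(=O)O
Why: Both acids are activated as N-hydroxysuccinimide esters (carbodiimide coupling) and each ester is aminolysed by the primary amine of one molecule of agmatine, whose guanidine stays protonated and unreactive at bicarbonate pH, which is mild enough to avoid enolisation or ring opening at C3.

**Compound list**
1 | 4-(tert-butyldimethylsilyloxy)benzaldehyde | O=Cc1ccc(O[Si](C)(C)C(C)(C)C)cc1 | starting material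
2 | (S)-but-3-yn-2-ol | C[C@H](O)C#C | starting material
3 | (S)-tert-butyl[4-(but-3-yn-2-yloxymethyl)phenoxy]dimethylsilane | C[C@H](OCc1ccc(O[Si](C)(C)C(C)(C)C)cc1)C#C | intermediate
4 | 1-iodo-2-(methoxymethoxy)benzene | COCOc1ccccc1I | starting material
5 | (S)-tert-butyl[4-({4-[2-(methoxymethoxy)phenyl]but-3-yn-2-yl}oxymethyl)phenoxy]dimethylsilane | C[C@H](OCc1ccc(O[Si](C)(C)C(C)(C)C)cc1)C#Cc1ccccc1OCOC | intermediate
6 | tert-butyl[4-({(2S,3Z)-4-[2-(methoxymethoxy)phenyl]but-3-en-2-yl}oxymethyl)phenoxy]dimethylsilane | C[C@H](OCc1ccc(O[Si](C)(C)C(C)(C)C)cc1)/C=C\c1ccccc1OCOC | intermediate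
7 | (1R,2R,3E)-1-[4-(tert-butyldimethylsilyloxy)phenyl]-2-[2-(methoxymethoxy)phenyl]pent-3-en-1-ol (major syn isomer; minor C1 epimer carried along) | C/C=C/[C@H](c1ccccc1OCOC)[C@@H](O)c1ccc(O[Si](C)(C)C(C)(C)C)cc1 | intermediate
8 | tert-butyldimethyl{4-[(2R,3R)-3-[(E)-prop-1-enyl]-2,3-dihydro-1-benzofuran-2-yl]phenoxy}silane (trans) | c1ccc2c(c1)[C@@H](/C=C/C)[C@H](c1ccc(O[Si](C)(C)C(C)(C)C)cc1)O2 | intermediate
9 | (2R,3R)-2-[4-(tert-butyldimethylsilyloxy)phenyl]-2,3-dihydro-1-benzofuran-3-carbaldehyde (not isolated) | c1ccc2c(c1)[C@@H](C=O)[C@H](c1ccc(O[Si](C)(C)C(C)(C)C)cc1)O2 | intermediate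
10 | (2R,3R)-2-[4-(tert-butyldimethylsilyloxy)phenyl]-2,3-dihydro-1-benzofuran-3-carboxylic acid | c1ccc2c(c1)[C@@H](C(=O)O)[C@H](c1ccc(O[Si](C)(C)C(C)(C)C)cc1)O2 | intermediate
11 | (2R,3R)-2-[4-(tert-butyldimethylsilyloxy)phenyl]-5-iodo-2,3-dihydro-1-benzofuran-3-carboxylic acid | Ic1ccc2c(c1)[C@@H](C(=O)O)[C@H](c1ccc(O[Si](C)(C)C(C)(C)C)cc1)O2 | intermediate
12 | acrylic acid | C=CC(=O)O | starting material
13 | (2R,3R)-5-[(E)-2-carboxyethenyl]-2-[4-(tert-butyldimethylsilyloxy)phenyl]-2,3-dihydro-1-benzofuran-3-carboxylic acid (not isolated) | OC(=O)/C=C/c1ccc2c(c1)[C@@H](C(=O)O)[C@H](c1ccc(O[Si](C)(C)C(C)(C)C)cc1)O2 | intermediate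
14 | (2R,3R)-5-[(E)-2-carboxyethenyl]-2-(4-hydroxyphenyl)-2,3-dihydro-1-benzofuran-3-carboxylic acid | OC(=O)/C=C/c1ccc2c(c1)[C@@H](C(=O)O)[C@H](c1ccc(O)cc1)O2 | intermediate
15 | agmatine sulfate, N-(4-aminobutyl)guanidine as its 1:1 salt with H2SO4 | NC(N)=NCCCCN.OS(=O)(=O)O | starting material
16 | 2,5-dioxopyrrolidin-1-yl (2R,3R)-5-{(E)-3-[(2,5-dioxopyrrolidin-1-yl)oxy]-3-oxoprop-1-enyl}-2-(4-hydroxyphenyl)-2,3-dihydro-1-benzofuran-3-carboxylate (not isolated) | O=C(/C=C/c1ccc2c(c1)[C@@H](C(=O)ON1C(=O)CCC1=O)[C@H](c1ccc(O)cc1)O2)ON1C(=O)CCC1=O | intermediate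
17 | (2R,3R)-N-(4-guanidinobutyl)-5-{(E)-3-[(4-guanidinobutyl)amino]-3-oxoprop-1-enyl}-2-(4-hydroxyphenyl)-2,3-dihydro-1-benzofuran-3-carboxamide | NC(N)=NCCCCNC(=O)/C=C/c1ccc2c(c1)[C@@H](C(=O)NCCCCN=C(N)N)[C@H](c1ccc(O)cc1)O2 | target

**Step count**
Total steps: 9. Longest linear sequence: 9 steps (1 and 2 through to 17); all other inputs are bought.

**Steps most likely to fail, with fallbacks**

Step 4 ([2,3]-Wittig rearrangement). n-BuLi may lithiate the allylic position or a ring position next to an oxygen substituent instead of the electron-rich benzylic CH2. The fallback makes the carbanion at a fixed site by reductive lithiation instead of deprotonation; it sets out from 1, 2 and 4 and comes back to the route at 7. Sonogashira coupling of 2 with 4 (Pd(PPh3)2Cl2, CuI, Et3N) gives (S)-4-[2-(methoxymethoxy)phenyl]but-3-yn-2-ol F1, and Lindlar hydrogenation gives (2S,3Z)-4-[2-(methoxymethoxy)phenyl]but-3-en-2-ol F2. Separately, reductive thioetherification of 1 with thiophenol (Et3SiH, BF3·OEt2) gives tert-butyldimethyl[4-(phenylsulfanylmethyl)phenoxy]silane F3. N-Chlorosuccinimide converts it to tert-butyl{4-[chloro(phenylsulfanyl)methyl]phenoxy}dimethylsilane F4, used crude to alkylate F2 (i-Pr2NEt, CH2Cl2, 0 °C). This gives the O,S-acetal tert-butyl[4-({[(2S,3Z)-4-[2-(methoxymethoxy)phenyl]but-3-en-2-yl]oxy}(phenylsulfanyl)methyl)phenoxy]dimethylsilane F5 as a mixture of acetal epimers. Lithium 4,4'-di-tert-butylbiphenylide (2 equiv, THF, −78 °C) cleaves the C–S bond, and the benzylic α-alkoxy organolithium undergoes the same [2,3]-shift to 7.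

Step 5 (acid cyclisation). The benzylic cation may lose a proton to give a conjugated diene, shift a hydride from C3, or the silyl ether may be lost. The fallback closes the ring by a palladium-catalysed C–O coupling with retention at the carbinol carbon, relying on the syn selectivity of the rearrangement; it sets out from 3 and comes back at 8. Sonogashira coupling of 3 with commercial 1-chloro-2-iodobenzene gives (S)-tert-butyl[4-({4-(2-chlorophenyl)but-3-yn-2-yl}oxymethyl)phenoxy]dimethylsilane F6. Lindlar hydrogenation gives tert-butyl[4-({(2S,3Z)-4-(2-chlorophenyl)but-3-en-2-yl}oxymethyl)phenoxy]dimethylsilane F7. n-BuLi in THF at −78 °C (the aryl chloride tolerates this) gives (1R,2R,3E)-1-[4-(tert-butyldimethylsilyloxy)phenyl]-2-(2-chlorophenyl)pent-3-en-1-ol F8. Intramolecular etherification (Pd(OAc)2, 2-(di-tert-butylphosphino)-1,1'-binaphthyl, Cs2CO3, toluene, 80 °C) then gives trans 8; the cis isomer from any minor anti carbinol is removed by chromatography.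

Step 9 (double amidation with unprotected agmatine). The activated C3 ester may open the ring by β-elimination of the phenoxide, or the bis-guanidine may be hard to separate from excess agmatine. The fallback uses a protected guanidine and a final global deprotection; it sets out from 14 and comes back at 17. Putrescine (excess) and N,N'-di-Boc-1H-pyrazole-1-carboxamidine give N,N'-di-Boc-agmatine F9. Coupling of 14 with F9 (2.2 equiv; 1-ethyl-3-(3-dimethylaminopropyl)carbodiimide, HOBt, DMF, 0 °C → rt) gives the chromatographable tetra-Boc bis-amide (2R,3R)-N-{4-[N',N''-bis(tert-butoxycarbonyl)guanidino]butyl}-5-[(E)-3-({4-[N',N''-bis(tert-butoxycarbonyl)guanidino]butyl}amino)-3-oxoprop-1-enyl]-2-(4-hydroxyphenyl)-2,3-dihydro-1-benzofuran-3-carboxamide F10. TFA/CH2Cl2 with anisole (0 °C → rt) removes the four Boc groups to give 17.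

Further compounds
F1 | step 4 | (S)-4-[2-(methoxymethoxy)phenyl]but-3-yn-2-ol | C[C@H](O)C#Cc1ccccc1OCOC
F2 | step 4 | (2S,3Z)-4-[2-(methoxymethoxy)phenyl]but-3-en-2-ol | C[C@H](O)/C=C\c1ccccc1OCOC
F3 | step 4 | tert-butyldimethyl[4-(phenylsulfanylmethyl)phenoxy]silane | CC(C)(C)[Si](C)(C)Oc1ccc(CSc2ccccc2)cc1
F4 | step 4 | tert-butyl{4-[chloro(phenylsulfanyl)methyl]phenoxy}dimethylsilane (racemic) | CC(C)(C)[Si](C)(C)Oc1ccc(C(Cl)Sc2ccccc2)cc1
F5 | step 4 | tert-butyl[4-({[(2S,3Z)-4-[2-(methoxymethoxy)phenyl]but-3-en-2-yl]oxy}(phenylsulfanyl)methyl)phenoxy]dimethylsilane (both acetal epimers) | C[C@H](OC(Sc1ccccc1)c1ccc(O[Si](C)(C)C(C)(C)C)cc1)/C=C\c1ccccc1OCOC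
F6 | step 5 | (S)-tert-butyl[4-({4-(2-chlorophenyl)but-3-yn-2-yl}oxymethyl)phenoxy]dimethylsilane | C[C@H](OCc1ccc(O[Si](C)(C)C(C)(C)C)cc1)C#Cc1ccccc1Cl
F7 | step 5 | tert-butyl[4-({(2S,3Z)-4-(2-chlorophenyl)but-3-en-2-yl}oxymethyl)phenoxy]dimethylsilane | C[C@H](OCc1ccc(O[Si](C)(C)C(C)(C)C)cc1)/C=C\c1ccccc1Cl
F8 | step 5 | (1R,2R,3E)-1-[4-(tert-butyldimethylsilyloxy)phenyl]-2-(2-chlorophenyl)pent-3-en-1-ol | C/C=C/[C@H](c1ccccc1Cl)[C@@H](O)c1ccc(O[Si](C)(C)C(C)(C)C)cc1
F9 | step 9 | N,N'-di-Boc-agmatine, 1-(4-aminobutyl)-2,3-bis(tert-butoxycarbonyl)guanidine | CC(C)(C)OC(=O)N=C(NCCCCN)NC(=O)OC(C)(C)C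
F10 | step 9 | tetra-Boc bis-amide, (2R,3R)-N-{4-[N',N''-bis(tert-butoxycarbonyl)guanidino]butyl}-5-[(E)-3-({4-[N',N''-bis(tert-butoxycarbonyl)guanidino]butyl}amino)-3-oxoprop-1-enyl]-2-(4-hydroxyphenyl)-2,3-dihydro-1-benzofuran-3-carboxamide | CC(C)(C)OC(=O)N=C(NCCCCNC(=O)/C=C/c1ccc2c(c1)[C@@H](C(=O)NCCCCNC(=NC(=O)OC(C)(C)C)NC(=O)OC(C)(C)C)[C@H](c1ccc(O)cc1)O2)NC(=O)OC(C)(C)C
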